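**Retrosynthetic overview**

1. Diffractaic acid ⇒ its benzyl ester (hydrogenolysis last) ⇒ depside C(=O)–O bond: 2,4-dimethoxy-3,6-dimethylbenzoic acid (ring A) plus benzyl 2,4-dihydroxy-3,6-dimethylbenzoate (ring B, bought as the methyl ester with the ring already in place).
2. The strategy rests on one feature of ring A: the C4 methoxy is para to the carboxyl-bearing C1 and next to C5, the only ring carbon with a hydrogen. This is the pattern a ketene acetal leaves on a 5-alkoxycarbonyl-2-pyrone.
3. Ring A ⇒ benzyl 4-methoxy-3,6-dimethyl-2-oxo-2H-pyran-5-carboxylate (supplies C1, C2, C3, C6 with the ester, one OMe and both methyls) plus 1,1-dimethoxyethene (supplies C4–OMe and C5–H): [4+2], then loss of CO2 and MeOH; new bonds C3–C4 and C5–C6.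
4. Pyrone ⇒ O-methylation of the 4-hydroxy-2-pyrone ⇒ benzyl acetoacetate plus methylmalonyl dichloride (from methylmalonic acid).
5. Ring order: the pyranone ring is made first and turned into benzene ring A in the key step; ring B is never built; the two rings are joined at the end.

Key step: step 4

Remark on the chemistry: the target is achiral. The only stereocentres on the route are the enolisable centres of 4 and the two bridgeheads of the transient racemic adduct 8, all destroyed in the step that forms them. The 1,1-dimethoxyethene is assumed to be used freshly distilled and acid-free.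

**Route**

Step 1
Reactants: 1 methylmalonic acid
Product: 2 methylmalonyl dichloride (2-methylpropanedioyl dichloride)
Conditions: SOCl2 (4 equiv), neat, 50 °C; distil at reduced pressure
Reagents that add atoms: thionyl chloride, O=S(Cl)Cl
Why: Standard conversion of a carboxylic acid into its chloride via the chlorosulfite (acyl substitution), driven by loss of SO2 and HCl; the moderate temperature should keep the malonic acid from decarboxylating.

Step 2
Reactants: 3 benzyl acetoacetate; 2 methylmalonyl dichloride
Product: 5 benzyl 4-hydroxy-3,6-dimethyl-2-oxo-2H-pyran-5-carboxylate, via acyclic keto acid chloride 4 (not isolated)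
Conditions: ClCH2CH2Cl, rt then 60 °C, N2 sweep
Reagents that add atoms: none
Why: Known pyranone annulation of a β-keto ester with a malonyl dichloride: the enol of 3 is C-acylated at its α-carbon to give 4, the acetyl enol oxygen then attacks the remaining acid chloride to close the lactone, and enolisation gives the 4-hydroxy-2-pyrone; the methyl group at pyrone C3 blocks the second annulation open to unsubstituted malonyl dichloride.

Step 3
Reactants: 5 benzyl 4-hydroxy-3,6-dimethyl-2-oxo-2H-pyran-5-carboxylate
Product: 6 benzyl 4-methoxy-3,6-dimethyl-2-oxo-2H-pyran-5-carboxylate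
Conditions: Me2SO4 (1.2 equiv), K2CO3, acetone, reflux
Reagents that add atoms: dimethyl sulfate, COS(=O)(=O)OC
Why: Williamson-type O-alkylation of the acidic vinylogous acid; the hard electrophile on the potassium salt is expected to favour the 4-methoxy-2-pyrone over the 2-methoxy-4-pyrone isomer and over C-methylation at C3.

Step 4
Reactants: 6 benzyl 4-methoxy-3,6-dimethyl-2-oxo-2H-pyran-5-carboxylate; 7 1,1-dimethoxyethene
Product: 10 benzyl 2,4-dimethoxy-3,6-dimethylbenzoate, via bicyclic lactone adduct 8 (not isolated), via trimethoxycyclohexadiene ester 9 (not isolated)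
Conditions: 7 (8 equiv), toluene, sealed tube, 130 °C
Reagents that add atoms: none
Why: Inverse-electron-demand Diels–Alder reaction of an alkoxycarbonyl-2-pyrone with a ketene acetal, a known reaction type: the diene C3=C4–C5=C6 of 6, made electron-poor by the lactone carbonyl and the C5 benzyl ester, adds the electron-rich alkene of 7 to give the bridged lactone 8. At the reaction temperature 8 should extrude CO2 by retro-[4+2] to give cyclohexadiene 9, which loses methanol (one ketal methoxy and a hydrogen of the adjacent CH2) to become aromatic. Ring A is closed by an intermolecular [4+2] addition, four pyrone carbons plus the two alkene carbons, forming arene bonds C3–C4 and C5–C6, not by cyclisation of a chain. No stereocentre is left: the two bridgehead centres of racemic 8 vanish on CO2 loss. The step needs a single regiochemistry, the CH2 of 7 to pyrone C6 and the ketal carbon to pyrone C3; this is secured because C6 is the electrophilic δ-terminus of the dienyl lactone and the β-carbon of the C5 enoate, while the 4-methoxy group makes C3 the nucleophilic end that captures the dimethoxycarbenium carbon. The donor methoxy and the methyl groups on both diene termini make 6 slower than a simple coumalate, hence the excess of 7, the sealed vessel and the high temperature.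

Step 5
Reactants: 10 benzyl 2,4-dimethoxy-3,6-dimethylbenzoate
Product: 11 2,4-dimethoxy-3,6-dimethylbenzoic acid
Conditions: H2 (1 atm), 10% Pd/C, EtOAc, rt
Reagents that add atoms: none
Why: Catalytic hydrogenolysis of the benzylic C–O bond frees the acid under neutral conditions and sidesteps saponification of an ester flanked by two ortho substituents; the aryl methyl ethers are inert.

Step 6
Reactants: 12 methyl 2,4-dihydroxy-3,6-dimethylbenzoate
Product: 13 2,4-dihydroxy-3,6-dimethylbenzoic acid
Conditions: KOH (10 equiv), DMSO–H2O, 80 °C, Ar; then 1 M HCl, 0 °C, quick extraction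
Reagents that add atoms: potassium hydroxide, [K+].[OH-]
Why: Saponification (acyl–oxygen cleavage by hydroxide, accelerated in aqueous DMSO) of the hindered salicylate-type ester; the phenoxide-carboxylate polyanion does not decarboxylate, and cold acidification with fast isolation should keep the free acid from protodecarboxylation.

Step 7
Reactants: 13 2,4-dihydroxy-3,6-dimethylbenzoic acid
Product: 14 benzyl 2,4-dihydroxy-3,6-dimethylbenzoate
Conditions: BnBr (1.05 equiv), KHCO3 (1.1 equiv), DMF, rt to 40 °C
Reagents that add atoms: benzyl bromide, BrCc1ccccc1
Why: Chemoselective SN2 O-alkylation of the carboxylate: KHCO3 deprotonates only the carboxylic acid, so the two phenols stay free and unbenzylated.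

Step 8
Reactants: 11 2,4-dimethoxy-3,6-dimethylbenzoic acid; 14 benzyl 2,4-dihydroxy-3,6-dimethylbenzoate
Product: 16 benzyl 4-[(2,4-dimethoxy-3,6-dimethylbenzoyl)oxy]-2-hydroxy-3,6-dimethylbenzoate, via mixed trifluoroacetic anhydride 15 (not isolated)
Conditions: TFAA (4 equiv), toluene, rt
Reagents that add atoms: none
Why: Mixed-anhydride esterification: TFAA turns the hindered, electron-rich acid 11 into anhydride 15, which ionises readily towards the aroylium ion and acylates the open 4-OH of 14, while the 2-OH is hydrogen-bonded to the ester carbonyl and flanked by two substituents and should stay free; any phenol trifluoroacetate is cleaved on aqueous work-up.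

Step 9
Reactants: 16 benzyl 4-[(2,4-dimethoxy-3,6-dimethylbenzoyl)oxy]-2-hydroxy-3,6-dimethylbenzoate
Product: 17 diffractaic acid
Conditions: H2 (1 atm), 10% Pd/C, EtOAc, rt
Reagents that add atoms: none
Why: Hydrogenolysis of the benzyl ester under neutral conditions should leave the depside aryl ester, the methyl ethers and the free phenol untouched and avoids any base that would cleave the depside link.

**Compound list**

1 | methylmalonic acid | CC(C(=O)O)C(=O)O | starting material
2 | methylmalonyl dichloride | CC(C(=O)Cl)C(=O)Cl | intermediate
3 | benzyl acetoacetate | CC(=O)CC(=O)OCc1ccccc1 | starting material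
4 | benzyl 2-acetyl-5-chloro-4-methyl-3,5-dioxopentanoate (enolisable centres, mixture; not isolated) | CC(=O)C(C(=O)OCc1ccccc1)C(=O)C(C)C(=O)Cl | intermediate
5 | benzyl 4-hydroxy-3,6-dimethyl-2-oxo-2H-pyran-5-carboxylate | CC1=C(C(=O)OCc2ccccc2)C(O)=C(C)C(=O)O1 | intermediate
6 | benzyl 4-methoxy-3,6-dimethyl-2-oxo-2H-pyran-5-carboxylate | COC1=C(C)C(=O)OC(C)=C1C(=O)OCc1ccccc1 | intermediate
7 | 1,1-dimethoxyethene | C=C(OC)OC | starting material
8 | benzyl 5,8,8-trimethoxy-1,4-dimethyl-3-oxo-2-oxabicyclo[2.2.2]oct-5-ene-6-carboxylate (racemic, bridgeheads fixed relative to each other by the bicycle; not isolated) | O=C1OC2(C)CC(OC)(OC)C1(C)C(OC)=C2C(=O)OCc1ccccc1 | intermediate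
9 | benzyl 4,4,6-trimethoxy-2,5-dimethylcyclohexa-1,5-diene-1-carboxylate (not isolated) | COC1=C(C)C(OC)(OC)CC(C)=C1C(=O)OCc1ccccc1 | intermediate
10 | benzyl 2,4-dimethoxy-3,6-dimethylbenzoate | COc1cc(C)c(C(=O)OCc2ccccc2)c(OC)c1C | intermediate
11 | 2,4-dimethoxy-3,6-dimethylbenzoic acid | COc1cc(C)c(C(=O)O)c(OC)c1C | intermediate
12 | methyl 2,4-dihydroxy-3,6-dimethylbenzoate | COC(=O)c1c(C)cc(O)c(C)c1O | starting material
13 | 2,4-dihydroxy-3,6-dimethylbenzoic acid | Cc1cc(O)c(C)c(O)c1C(=O)O | intermediate
14 | benzyl 2,4-dihydroxy-3,6-dimethylbenzoate | Cc1cc(O)c(C)c(O)c1C(=O)OCc1ccccc1 | intermediate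
15 | 2,4-dimethoxy-3,6-dimethylbenzoic trifluoroacetic anhydride (not isolated) | COc1cc(C)c(C(=O)OC(=O)C(F)(F)F)c(OC)c1C | intermediate
16 | benzyl 4-[(2,4-dimethoxy-3,6-dimethylbenzoyl)oxy]-2-hydroxy-3,6-dimethylbenzoate | COc1cc(C)c(C(=O)Oc2cc(C)c(C(=O)OCc3ccccc3)c(O)c2C)c(OC)c1C | intermediate
17 | diffractaic acid | COc1cc(C)c(C(=O)Oc2cc(C)c(C(=O)O)c(O)c2C)c(OC)c1C | target

**Step count**

Total steps: 9. Longest linear sequence: 7 steps (steps 1, 2, 3, 4, 5, 8, 9, from methylmalonic acid 1); the ring B branch (steps 6, 7) joins at step 8.

**Steps most likely to fail**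

Step 4 (highest risk). The cycloaddition may not keep pace with thermal oligomerisation of the ketene acetal. The 4-methoxy donor raises the diene LUMO, both bonding termini (pyrone C3 and C6) carry methyl groups, and the C5 ester is pushed out of conjugation by its two neighbours. A second failure mode is hydrolysis of the ketal of 9 by adventitious acid and water, which would end in a C4 phenol in place of the methyl ether. Fallback, with ring A taken from a preformed arene instead of being built: it sets out from 14 and comes back at 10. Both phenols of 14 are methylated with excess Me2SO4 and K2CO3 in refluxing acetone (the chelated 2-OH needs the excess and a long reaction time), which should give 10 directly; no compound outside the list is made (F0).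

Step 2. The dichloride may lose HCl to chlorocarbonyl(methyl)ketene, which can oligomerise or O-acylate the enol instead of C-acylating it, and the HCl evolved may cleave the benzyl ester. Fallback, with C–C bond formation separated from lactonisation: it sets out from 3 and comes back at 5. Commercial diethyl methylmalonate (CCOC(=O)C(C)C(=O)OCC) is half-saponified (KOH 1 equiv, EtOH, rt; then HCl) to ethyl hydrogen methylmalonate F1. F1 is converted with (COCl)2 and catalytic DMF in CH2Cl2 into ethyl 3-chloro-2-methyl-3-oxopropanoate F2. The magnesium chelate of 3 (MgCl2, pyridine, CH2Cl2, 0 °C) is C-acylated with F2 to give 1-benzyl 5-ethyl 2-acetyl-4-methyl-3-oxopentanedioate F3. This 3,5-dioxo ester should lactonise through its acetyl enol oxygen (catalytic DBU, toluene, reflux, loss of ethanol) to 5.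

Step 6. Hydroxide attack on the ester is retarded once both phenols are deprotonated and the ester sits between O⁻ and CH3, and forcing the temperature or a slow acidification invites loss of CO2 from the product. A mere change of conditions would be the acylium pathway in cold concentrated H2SO4. Fallback, with ring B carried as the aldehyde so that no ester exchange and no benzyl group are needed: it sets out from 11 and comes back at 17. Acid 11 is coupled by the same TFAA method (toluene, rt) with commercial 2,4-dihydroxy-3,6-dimethylbenzaldehyde (Cc1cc(O)c(C)c(O)c1C=O) to give 4-formyl-3-hydroxy-2,5-dimethylphenyl 2,4-dimethoxy-3,6-dimethylbenzoate F4. Pinnick oxidation of F4 (NaClO2, NaH2PO4, 2-methyl-2-butene, t-BuOH–H2O, rt) should then give 17, and steps 6, 7, 8 and 9 are not needed.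

**Further compounds**

F0 | step 4 | none | none
F1 | step 2 | ethyl hydrogen methylmalonate (3-ethoxy-2-methyl-3-oxopropanoic acid, racemic) | CCOC(=O)C(C)C(=O)O
F2 | step 2 | ethyl 3-chloro-2-methyl-3-oxopropanoate (racemic) | CCOC(=O)C(C)C(Cl)=O
F3 | step 2 | 1-benzyl 5-ethyl 2-acetyl-4-methyl-3-oxopentanedioate (enolisable centres, mixture) | CCOC(=O)C(C)C(=O)C(C(C)=O)C(=O)OCc1ccccc1
F4 | step 6 | 4-formyl-3-hydroxy-2,5-dimethylphenyl 2,4-dimethoxy-3,6-dimethylbenzoate | COc1cc(C)c(C(=O)Oc2cc(C)c(C=O)c(O)c2C)c(OC)c1C
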